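In a one-step world, a charge of ligand against a charge of complex is a single subtraction. Here each starting complex can take two incoming ligands, so you count double.

in all of them: starting complex 0.38 M
- zeta: incoming ligand 0.47 M; run made earlier
- theta: incoming ligand 0.85 M; run made earlier
- beta: incoming ligand 1.1 M; run made earlier
- alder: incoming ligand 0.950 M; time 3.0 min
- birch: incoming ligand 1.14 M; time 3.0 min
- larch: incoming ligand 0.570 M; time 3.0 min

| run | time / min | complex with one exchanged / % | complex with two exchanged / % |
|---|---|---|---|
| zeta | 0.250 | 11.1 | 3.3 |
| zeta | 0.833 | 24.1 | 9.0 |
| zeta | 1.33 | 25.8 | 14.3 |
| zeta | 2.00 | 25.8 | 17.9 |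
| zeta | 3.00 | 26.5 | 19.8 |
| theta | 0.250 | 16.8 | 3.7 |
| theta | 0.417 | 23.4 | 8.8 |
| theta | 0.833 | 26.2 | 23.2 |
| theta | 1.50 | 22.2 | 33.4 |
| theta | 3.00 | 16.0 | 38.7 |
| beta | 0.250 | 20.5 | 6.3 |
| beta | 0.417 | 23.1 | 14.5 |
| beta | 0.833 | 23.9 | 30.2 |
| beta | 1.50 | 18.5 | 44.0 |
| beta | 3.00 | 8.0 | 44.7 |

(readings scatter by 1 percentage point)

- the numbers in the tables scatter by 1 percentage point (one standard deviation)
- steps thought possible: starting complex + incoming ligand -> leaving ligand + complex with one exchanged; complex with one exchanged + incoming ligand -> leaving ligand + complex with two exchanged; complex with two exchanged <-> isomer of the product

* which of these holds the largest part of the starting complex at the end of alder (starting complex / complex with one exchanged / complex with two exchanged)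
* which of these holds the largest part of the starting complex at the end of birch (starting complex / complex with one exchanged / complex with two exchanged)
* which of these holds the largest part of the starting complex at the end of larch (starting complex / complex with one exchanged / complex with two exchanged)
* complex with one exchanged at the end of birch, in percent of the starting complex charged

Birch has a ligand cover of 1.50, the incoming ligand charged over twice the starting complex charged. Below a cover of one, the incoming ligand is the limiting reagent for the double exchange. Above one, a floor of one minus the inverse of the cover stays unused, which for birch is 33.3% of its charge.

The readings straddle that crossing. Zeta, at a cover of 0.618, holds complex with one exchanged level, 25.8% at 1.33 min and 26.5% at 3.00 min. Beta, at 1.45, falls from 23.9% at 0.833 min to 8.0% at 3.00 min. Birch therefore sits with beta, and you can bracket it by hand. Theta's end reading of 16.0% is a loose ceiling for birch. Beta's end reading plus one scatter tightens it to 9.00%, since birch carries more ligand on the same complex. For the lower end, an estimate from scattered readings and no strict bound, run the fall from theta to beta straight on to birch's charge and take off one scatter, which gives 5.72%.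

The forecast, holding that “Birch is slightly richer than beta”, names as largest holder complex with two exchanged for alder, complex with two exchanged for birch and starting complex for larch. Its 7.5% of complex with one exchanged for birch lies inside my bracket.

The largest holders turn out to be complex with two exchanged in alder, complex with two exchanged in birch and starting complex in larch, and birch ends with 8.50% of complex with one exchanged, also inside the bracket.

    starting complex + incoming ligand → leaving ligand + complex with one exchanged (k = 0.0200 M⁻¹ s⁻¹)
    complex with one exchanged + incoming ligand → leaving ligand + complex with two exchanged (k = 0.0380 M⁻¹ s⁻¹)
    complex with two exchanged ⇌ isomer of the product (K = 14.0, k = 0.00570 s⁻¹)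

Birch kept 41.9% of its incoming ligand at 3.00 min and 33.3% at 30.0 min, level with the floor of 33.3% that a cover of 1.50 gives. Now charge 1.5 M of starting complex instead, holding the ligand and the time. The cover drops to 0.380, less ligand than both exchanges need. That neighbouring flask has 0.402% of its incoming ligand left at 3.00 min, with 25.8% as complex with one exchanged, and its largest holder is starting complex, at 49.3%.

The data were computed from invented constants; the scatter is artificial.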